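The data stem from a simulated flask with constants of no real substance.

Take one percentage point of Z lost late in the birch run and ask where it goes.

| setting | birch | elm | winter | dawn | dusk | spring |
|---|---|---|---|---|---|---|
| X | 0.13 M | 0.13 M | 0.13 M (fed, over 20 h) | 0.13 M | 0.13 M | 0.13 M |
| Q | 0.143 M | 0.21 M | 0.143 M | 0.143 M | 0.143 M (fed, over 20 h) | 0.143 M (in portions, 4, over 20 h) |
| remark | run made earlier | run made earlier | all else is in the flask from the start; the feed brings no volume worth counting | everything together at the start | all else is in the flask from the start; the feed brings no volume worth counting | first portion at the start, last at 20 h |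
| time |  |  | 25 h | 25 h | 25 h | 25 h |

| run | time / h | Z / % | X / % |
|---|---|---|---|
| birch | 2.00 | 39.4 | 35.8 |
| birch | 6.00 | 29.9 | 34.1 |
| birch | 12.0 | 20.4 | 37.8 |
| birch | 20.0 | 15.5 | 40.1 |
| birch | 25.0 | 13.5 | 40.9 |
| elm | 0.417 | 35.9 | 54.6 |
| elm | 0.833 | 40.5 | 37.1 |
| elm | 1.33 | 39.9 | 28.2 |
| elm | 2.50 | 32.3 | 19.6 |
| elm | 5.00 | 23.3 | 17.3 |

(standard deviation of a reading: 0.5 percentage points)



1. the best flask by amount of Z, in percent of the X charged; "all alike" if 1.5 percentage points covers them all (winter / dawn / dusk / spring / all alike)
2. amount of Z at the end, in percent of the X charged, winter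
3. amount of Z at the end, in percent of the X charged, dawn
4. amount of Z at the end, in percent of the X charged, dusk
5. amount of Z at the end, in percent of the X charged, spring

From 6.00 h to 25.0 h, birch loses 16 percentage points of Z while X regains 6.8 points. So the reading is 41.5% for the return chance, the points of X regained per point of Z lost. The rest of that Z goes on to something no reading shows.

Two chemists read this differently. The first says the charge counts: the flasks get the same X and Q, a Z that turns back hands its Q on, and so the dosing washes out and the four flasks end near birch's 13.5%.

The second says this washing-out is slow. The 5.00 h after the last dosing are shorter than birch's stretch of 19.0 h, and at birch's mean pace over that stretch they cost 4.3 points. If spring's last portion lifts Z back to birch's level at 6.00 h, spring ends near 25.6%. I side with the second: spring comes first, dusk belongs on its side, and dawn, a repeat of birch, stays near 13.5%.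

The forecast also takes the second side, with spring best at 22%, dusk 17.5%, dawn 13.5% and winter 12.7%, since “the last portion at 20 h regenerates Z”.

The simulation gives winter 12.8%, dawn 13.0%, dusk 22.7% and spring 25.0%, so spring is best.

    X + Q ⇌ E + Z (K = 8.90, k = 8.40 M⁻¹ h⁻¹)
    Z + Q ⇌ E + D (K = 83.0, k = 3.70 M⁻¹ h⁻¹)
    D + Q ⇌ E + J (K = 2.10, k = 0.370 M⁻¹ h⁻¹)
    J + Q ⇌ E + G (K = 76.0, k = 7.20 M⁻¹ h⁻¹)
    Z + Q → L (k = 2.50 M⁻¹ h⁻¹)

The largest single effect on spring's Z is the return of E + Z to X + Q: the same run without that return ends at 42.4%, not 25.0%. The first chemist's washing-out does appear, late and lower than birch's last reading: by 250 h, spring's Z stands at 7.21% and winter's at 7.23%. Reckoned with the return chance, spring's X goes from 36.0% to an estimated 43.4% by then, and the flask holds 43.7%; for dusk the estimate is 43.2%, and the flask holds 43.7%.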